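## Analysis of the target

The target is a depsidone. Ring A (C1 OMe, C2 H, C3 Me, C4 acyl carbon, C5 ether oxygen, C6 CH2OH) and ring B (C1' ether oxygen, C2' ester oxygen, C3' Me, C4' OH, C5' lactone carbonyl, C6' lactol carbon) are joined by an ester from the C4 carboxyl to the C2' oxygen and by an ether between C5 and C1', which together close a seven-membered dioxepinone; a five-membered hydroxy lactone is fused to ring B across C5' and C6'. Constitutionally it is stictic acid with the ring A formyl group at the alcohol oxidation level. The only stereocentre is the lactol carbon on C6', which is (R) (ring oxygen > hydroxyl > C6' > H), so there is no second centre to relate it to. It is an acyl hemiacetal that can open to an ortho-formyl benzoic acid, hence configurationally labile, and it has to be fixed at the very end under neutral conditions. Sensitive groups are the aryl ester of the seven-membered ring (opened by hydroxide or alkoxide), the lactol (opened by base, reduced by hydride) and the C6 benzylic alcohol, which sits between two ring oxygens and so ionises in strong acid and is easily oxidised. The difficulty lies in two almost fully substituted benzene rings, in placing ester and ether the right way round on the adjacent oxygens at C2' and C1', and in the late, labile stereocentre. The strategy rests on ring A being an orsellinate: the C4 carboxyl lies between the C3 methyl and the C5 oxygen, with the C1 oxygen para to it, which is the pattern of a folded tetraketide, so ring A can be grown from a linear eight-carbon acyl chain already esterified to the C2' oxygen. A second enabling feature is that C1' is para to the C4' hydroxyl, which allows the ether to be closed afterwards by phenol oxidation.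

## Retrosynthetic reasoning

**25 to 24.** The stereocentre of 25 cannot survive acid, base or protic equilibration, so the last operation must not touch the C–O bonds at the lactol carbon. Removal of acetyl groups from diacetate 24 at the acyl carbon, by an enzyme in a neutral medium, meets this requirement and retains configuration.

**24 to 23.** Racemic lactol 23 epimerises by reversible opening of its lactol ring, so its enantiomers interconvert. An enantioselective acyl transfer can therefore funnel all material into one acylal (dynamic kinetic resolution). No chiral material is needed anywhere earlier in the route.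

**23 to 22.** The hydroxy lactone is the ring-closed form of an ortho-formyl benzoic acid. In 22 the C6' aldehyde is masked as a dimethyl acetal, the C5' acid as a tert-butyl ester and the C6 alcohol as a silyl ether. One aqueous acid treatment has to remove all three without ionising the benzylic alcohol.

**22 to 21.** The C5–O–C1' ether bond is cut. C1' is para to the C4' hydroxyl and is the only unsubstituted carbon of ring B, so the forward reaction is a phenol oxidative coupling. The ester, made earlier, holds the C5 hydroxyl next to C1'. The ester is not cut at this stage, because forming it is the task of the key step.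

**21 to 20 to 18 to 17.** The silyl ether is removed. The C6–CH2OH bond is then cut: C6 is the only open carbon ortho to the C5 hydroxyl, so a phenol-templated one-carbon delivery can place it. The C1 O-methyl is removed last: in 17 the C1 hydroxyl is the only phenol not hydrogen-bonded to an ester carbonyl, so it can be methylated selectively.

**17 to 5 and 14 (key disconnection).** The ester C–O bond between the depside carbonyl and the C2' oxygen and the ring A C3–C4 bond are cut. Ring A unravels into the eight-carbon triketo chain of 16, which comes from acylketene 15 and phenol 14, and 15 is stored as dioxinone 5. The gain is that ring A needs no stepwise aromatic substitution and arrives already joined to the correct oxygen of ring B.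

**5 to 3 to 1.** Two successive C-acylations at the terminus of the dioxinone side chain lead back to commercial 1.

**14 to 6.** The C5' carboxyl is introduced at the bromine-bearing carbon of 11 (via aryllithium 12 to ester 13). The acetal comes from aldehyde 10, and the bromine is placed on the symmetrical arene 8 (giving 9). Aldehyde 10 arises from the ester carbon of commercial 6 by reduction and re-oxidation (7, 8, 9, 10). The ester carbon of 6 has to become the formyl carbon C6', because only then does the new carboxyl fall between that carbon and a ring oxygen.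

## Alternatives that were turned down

**Alternative 1: aryne insertion into a ring B carbonate.**
- Disconnection: both depsidone bonds are cut at once, the C5–O ether and the C4–carbonyl bond. Ring A becomes an aryne (C4≡C5) and the ester carbonyl a cyclic carbonate spanning the C1' and C2' oxygens. The two rings are tied beforehand through a mixed acetal between the C6 hydroxymethyl oxygen and the lactol carbon (precursor A2).
- Forward key step: a fluoride source unveils the aryne from the silyl triflate of A2, the C1' oxygen adds to C5, and the C4 aryl anion is acylated at the carbonate carbon. This gives acetal-bridged depsidone A1 with a seven- and an eight-membered ring formed together.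
- For: ether and ester form in one redox-neutral step, and the tether masks the CH2OH and the lactol at the same time. On this point it is stronger than the chosen route, whose oxidative ether closure is its weakest later step.
- Against: A2 needs a pentasubstituted ring A silyl triflate built by stepwise aromatic substitution, plus a mixed-acetal union of a benzylic alcohol with a hydroxy lactone. The aryne has no electronic bias (a methyl and an alkyl group flank it), so regiochemistry rests on the tether alone. Fluoride can open the carbonate on its own. Insertion into a carbonate C–O bond with two medium rings forming has no close precedent. Release of the lactol from A1 needs acid at an electron-rich benzylic acetal. A1 is racemic at the acetal carbon, so the final resolution remains.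
- Comparison: the chosen route offers a precursor reached by short, ordinary chemistry and a ring-forming step of a known type.

**Alternative 2: carboxylate-directed C–H annulation.**
- Disconnection: the bond between C6' and the lactol carbon is cut, so the lactol carbon is added last to depsidone acid A5.
- Forward key step: a cationic Cp*Rh catalyst of trivalent rhodium annulates the C5' carboxyl and the C6'–H of A5 with vinylene carbonate A4 to give fused isocoumarin A3. Oxidative cleavage of the enol ester double bond and formate hydrolysis then leave the hydroxy lactone.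
- For: the sensitive carbon enters late, ring B needs no acid-labile masks during the sequence (a real advantage over the chosen route), and the only C–H ortho to the carboxyl is C6'–H.
- Against: it is an end-game, not an assembly. A5 still needs ring A, the ester and the ether. A5 is a salicylic acid whose phenol, seven-membered aryl lactone and benzylic acetate must survive a hot cationic metal system. C6'–H is flanked by the diaryl ether. Two carbons are installed to keep one, and the excision needs an alkene-cleaving oxidant next to the electron-rich ring A. About three operations are spent on one carbon.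
- Comparison: the chosen route carries that carbon from the start as the ester carbon of commercial 6 at no cost.

**Alternative 3: ketene acetal Diels–Alder.**
- Disconnection: ring A is cut at C2–C3 and C4–C5, giving ring B dienyl ketene acetal A8 (the C1' and C2' oxygens tied as a 2-alkylidene benzodioxole) and phenyl but-2-ynoate A7.
- Forward key step: cycloaddition, then base-induced aromatisation that expels one dioxole oxygen from the spiro carbon C5. The freed C2' aryloxide lactonises on the C4 aryl ester, displacing the aryloxide of A7, to give protected depsidone A6.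
- For: ring A, ether and ester come from one cascade, the diene polarity matches the ynoate (C2 to the β-carbon), and the C6 side chain is in place from the start, so no later hydroxymethylation is needed. On that last point it is stronger than the chosen route.
- Against: nothing decides which dioxole oxygen leaves C5. Loss of the C1' oxygen gives the isomer with ether and ester interchanged, and the two oxygens differ only through remote ring B substituents. A8 is a hydrolytically fragile, tetrasubstituted ketene acetal of a hexasubstituted catechol and would be long to make. A7 is a sluggish dienophile toward a diene with a fully substituted terminus.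
- Comparison: in the chosen route the ester oxygen is fixed by which phenol is free, and the ether carbon is fixed by its para relation to C4'–OH.

Key step: step 10

Assumption: the C6' lactol of 25 is taken to hold its configuration as a solid and in neutral aprotic solution, and the (R) sense of the lipase is assigned from the empirical rule for secondary alcohols with the fused ring B carbon as the large and the lactone oxygen as the medium substituent.

## Route

Step 1
Reactants: 1 2,2,6-trimethyl-4H-1,3-dioxin-4-one
Product: 3 2,2-dimethyl-6-(2-oxopropyl)-4H-1,3-dioxin-4-one, via lithium dienolate 2 (not isolated)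
Conditions: LiN(SiMe3)2 (1 equiv per 1), THF, −78 °C; AcCl (0.5 equiv), −78 °C; aq. NH4Cl
Reagents that add atoms: acetyl chloride, CC(Cl)=O
Why: Deprotonation of the 6-methyl group gives extended enolate 2, which is acylated at its terminal carbon (vinylogous Claisen condensation); half of 2 is consumed by the more acidic product, hence the stoichiometry.

Step 2
Reactants: 3 2,2-dimethyl-6-(2-oxopropyl)-4H-1,3-dioxin-4-one
Product: 5 6-(2,4-dioxopentyl)-2,2-dimethyl-4H-1,3-dioxin-4-one, via dilithium dianion 4 (not isolated)
Conditions: LiN(iPr)2 (2.3 equiv), THF, −78 °C; MeC(O)N(OMe)Me, −78 to −20 °C; aq. NH4Cl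
Reagents that add atoms: N-methoxy-N-methylacetamide, CC(=O)N(C)OC
Why: Double deprotonation, first at the methylene between the two acceptors and then at the terminal methyl, gives dianion 4, which reacts at its more basic terminal carbon with the Weinreb amide (Claisen condensation of a β-dicarbonyl dianion); the chelated tetrahedral adduct prevents further addition.

Step 3
Reactants: 6 methyl 3,5-dihydroxy-4-methylbenzoate
Product: 7 methyl 3,5-bis(benzyloxy)-4-methylbenzoate
Conditions: BnBr (2.4 equiv), K2CO3, DMF, 60 °C
Reagents that add atoms: benzyl bromide, BrCc1ccccc1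
Why: Williamson ether synthesis on both phenols; benzyl ethers survive hydride, organolithium and mild acid and are later removed by hydrogenolysis, which leaves an acetal and a tert-butyl ester alone.

Step 4
Reactants: 7 methyl 3,5-bis(benzyloxy)-4-methylbenzoate
Product: 8 [3,5-bis(benzyloxy)-4-methylphenyl]methanol
Conditions: LiAlH4, THF, 0 °C to rt; aqueous NaOH work-up
Reagents that add atoms: none
Why: LiAlH4 reduction of the ester to the benzylic alcohol; this carbon is destined to be the C6' formyl carbon and is brought to the aldehyde level in step 6.

Step 5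
Reactants: 8 [3,5-bis(benzyloxy)-4-methylphenyl]methanol
Product: 9 [3,5-bis(benzyloxy)-2-bromo-4-methylphenyl]methanol
Conditions: NBS (1.0 equiv), MeCN, 0 °C, dark
Reagents that add atoms: N-bromosuccinimide, O=C1CCC(=O)N1Br
Why: Electrophilic aromatic bromination; the two open ring positions are equivalent, each ortho to one benzyloxy group and para to the other, so one equivalent should give the monobromide that marks the future C5'.

Step 6
Reactants: 9 [3,5-bis(benzyloxy)-2-bromo-4-methylphenyl]methanol
Product: 10 3,5-bis(benzyloxy)-2-bromo-4-methylbenzaldehyde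
Conditions: MnO2 (activated, excess), CH2Cl2, rt
Reagents that add atoms: none
Why: MnO2 oxidation of a benzylic alcohol stops at the aldehyde; the aryl bromide and benzyl ethers are inert.

Step 7
Reactants: 10 3,5-bis(benzyloxy)-2-bromo-4-methylbenzaldehyde
Product: 11 3,5-bis(benzyloxy)-2-bromo-4-methylbenzaldehyde dimethyl acetal
Conditions: HC(OMe)3, MeOH, TsOH·H2O (cat.), rt; Et3N quench
Reagents that add atoms: trimethyl orthoformate, COC(OC)OC; methanol, CO
Why: Acid-catalysed acetalisation driven by the orthoformate as water scavenger; the acetal masks the aldehyde against the organolithium of step 8 and the enolates of step 10.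

Step 8
Reactants: 11 3,5-bis(benzyloxy)-2-bromo-4-methylbenzaldehyde dimethyl acetal
Product: 13 tert-butyl 2,4-bis(benzyloxy)-6-(dimethoxymethyl)-3-methylbenzoate, via aryllithium 12 (not isolated)
Conditions: n-BuLi (1.05 equiv), THF, −78 °C, 10 min; Boc2O (1.5 equiv), −78 °C to rt; aq. NH4Cl
Reagents that add atoms: di-tert-butyl dicarbonate, CC(C)(C)OC(=O)OC(=O)OC(C)(C)C
Why: Bromine–lithium exchange at −78 °C outruns deprotonation of the benzylic ether methylenes (the reason for exchange instead of direct ortho-lithiation) and gives aryllithium 12, held by the flanking acetal and benzyloxy oxygens; acylation by Boc2O gives the tert-butyl ester, whose bulk between two ortho groups stops a second addition.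

Step 9
Reactants: 13 tert-butyl 2,4-bis(benzyloxy)-6-(dimethoxymethyl)-3-methylbenzoate
Product: 14 tert-butyl 6-(dimethoxymethyl)-2,4-dihydroxy-3-methylbenzoate
Conditions: H2 (1 atm), Pd/C (10%), EtOAc, Et3N (trace), rt
Reagents that add atoms: none
Why: Hydrogenolysis of both benzyl ethers under neutral conditions; the trace of amine keeps the acetal from acid-catalysed loss and the tert-butyl ester is untouched.

Step 10
Reactants: 5 6-(2,4-dioxopentyl)-2,2-dimethyl-4H-1,3-dioxin-4-one (1.3 equiv); 14 tert-butyl 6-(dimethoxymethyl)-2,4-dihydroxy-3-methylbenzoate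
Product: 17 tert-butyl 4-[(2,4-dihydroxy-6-methylbenzoyl)oxy]-6-(dimethoxymethyl)-2-hydroxy-3-methylbenzoate, via acylketene 15 (not isolated), via triketo ester 16 (not isolated)
Conditions: PhMe, 110 °C, 1 h; then Et3N (3 equiv), CH2Cl2, 0 °C to rt; AcOH quench
Reagents that add atoms: none
Why: Heating 5 triggers a retro-hetero-Diels–Alder fragmentation that expels the ketal carbon as acetone and leaves acylketene 15. The ketene is captured by the C2' hydroxyl of 14, the O–H adding across it through a six-centre array that includes the neighbouring ketone oxygen, to give aryl 3,5,7-trioxooctanoate 16. Triethylamine then enolises the chain C2 methylene, which adds to the chain C7 ketone in a 6-(enolendo)-exo-trig aldol closure that forms ring A (its C3–C4 bond); E1cB loss of water and enolisation of the two remaining ketones give the aromatic 2,4-dihydroxy-6-methylbenzoate of 17. The closest known reaction type is thermolysis of diketo-dioxinones with capture of the acylketene by alcohols or phenols and aldol aromatisation to resorcylate esters, a laboratory form of polyketide cyclisation. No stereocentre is formed. Two selectivities are needed. Site selectivity between the phenols of 14 rests on the C4' hydroxyl being held in a six-membered hydrogen bond to the tert-butyl ester carbonyl and flanked by the C3' methyl and the ester, while the C2' hydroxyl is free and has one open flank. Within 16, the aldol at C7 must outrun attack of the chain C6 carbon or the C5 enol oxygen on the aryl ester, either of which would expel ring B; this rests on the ketone being the better electrophile under a weak amine base at or below room temperature, conditions the acetal and tert-butyl ester also tolerate.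

Step 11
Reactants: 17 tert-butyl 4-[(2,4-dihydroxy-6-methylbenzoyl)oxy]-6-(dimethoxymethyl)-2-hydroxy-3-methylbenzoate
Product: 18 tert-butyl 6-(dimethoxymethyl)-2-hydroxy-4-[(2-hydroxy-4-methoxy-6-methylbenzoyl)oxy]-3-methylbenzoate
Conditions: MeI (1.1 equiv), K2CO3 (1.1 equiv), acetone, rt
Reagents that add atoms: iodomethane, CI
Why: Williamson methylation with one equivalent of base; the C1 hydroxyl (para to the depside carbonyl) is the only phenol not hydrogen-bonded to an ester carbonyl and is the most acidic, the usual selectivity of 2,4-dihydroxybenzoates.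

Step 12
Reactants: 18 tert-butyl 6-(dimethoxymethyl)-2-hydroxy-4-[(2-hydroxy-4-methoxy-6-methylbenzoyl)oxy]-3-methylbenzoate
Product: 20 tert-butyl 6-(dimethoxymethyl)-2-hydroxy-4-{[2-hydroxy-3-(hydroxymethyl)-4-methoxy-6-methylbenzoyl]oxy}-3-methylbenzoate, via benzodioxaborin 19 (not isolated)
Conditions: PhB(OH)2 (1.5 equiv), (CH2O)n, EtCO2H (cat.), PhMe, 4 Å MS, 90 °C; then 30% aq. H2O2, THF, 0 °C
Reagents that add atoms: formaldehyde (from paraformaldehyde), C=O; phenylboronic acid, OB(O)c1ccccc1 (boron and phenyl are retained only in 19)
Why: Boronate-templated ortho-hydroxymethylation: the C5 phenol forms an aryloxyboronate that delivers formaldehyde through a six-membered array to C6, the only open ortho carbon, and the product is held as cyclic boronate 19, which blocks diarylmethane formation until H2O2 releases the diol. Ring B has no open carbon ortho to its phenol.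

Step 13
Reactants: 20 tert-butyl 6-(dimethoxymethyl)-2-hydroxy-4-{[2-hydroxy-3-(hydroxymethyl)-4-methoxy-6-methylbenzoyl]oxy}-3-methylbenzoate
Product: 21 tert-butyl 4-{[3-({[tert-butyl(dimethyl)silyl]oxy}methyl)-2-hydroxy-4-methoxy-6-methylbenzoyl]oxy}-6-(dimethoxymethyl)-2-hydroxy-3-methylbenzoate
Conditions: TBSCl (1.1 equiv), imidazole, CH2Cl2, 0 °C
Reagents that add atoms: tert-butyldimethylsilyl chloride, CC(C)(C)[Si](C)(C)Cl
Why: Silylation of the primary alcohol; both phenols are hydrogen-bonded to ester carbonyls and flanked on both sides, so stoichiometric silyl chloride should leave them free. The ether shields the benzylic alcohol from MnO2 in step 14.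

Step 14
Reactants: 21 tert-butyl 4-{[3-({[tert-butyl(dimethyl)silyl]oxy}methyl)-2-hydroxy-4-methoxy-6-methylbenzoyl]oxy}-6-(dimethoxymethyl)-2-hydroxy-3-methylbenzoate
Product: 22 tert-butyl 4-({[tert-butyl(dimethyl)silyl]oxy}methyl)-6-(dimethoxymethyl)-8-hydroxy-3-methoxy-1,9-dimethyl-11-oxo-11H-dibenzo[b,e][1,4]dioxepine-7-carboxylate
Conditions: MnO2 (activated, 15 equiv), CHCl3 (5 mM), rt
Reagents that add atoms: none
Why: Phenol oxidative coupling of a depside to a depsidone: oxidation of the ring B phenol places radical or cation character at C1', the carbon para to the C4' hydroxyl and the only unsubstituted one on ring B, and the C5 hydroxyl, held next to it by the ester, closes the seven-membered ether; tautomerisation restores the C4' phenol.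

Step 15
Reactants: 22 tert-butyl 4-({[tert-butyl(dimethyl)silyl]oxy}methyl)-6-(dimethoxymethyl)-8-hydroxy-3-methoxy-1,9-dimethyl-11-oxo-11H-dibenzo[b,e][1,4]dioxepine-7-carboxylate
Product: 23 racemic 1,4-dihydroxy-11-(hydroxymethyl)-10-methoxy-5,8-dimethyl-1H-isobenzofuro[4,5-b][1,4]benzodioxepine-3,7-dione
Conditions: 1 M aq. H2SO4/THF (1:3), 45 °C
Reagents that add atoms: water, O
Why: Aqueous acid hydrolyses the dimethyl acetal and the silyl ether; the ortho-formyl group then assists loss of the tert-butyl group (attack of its hydrate hydroxyl on the ester carbonyl, or capture of the oxocarbenium ion by the ester carbonyl oxygen and loss of the tert-butyl cation), and the product settles as the ring-closed hydroxy lactone. A non-nucleophilic acid in water keeps the C6 benzylic alcohol from being trapped as a halide; the lactol centre forms as the racemate.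

Step 16
Reactants: 23 racemic 1,4-dihydroxy-11-(hydroxymethyl)-10-methoxy-5,8-dimethyl-1H-isobenzofuro[4,5-b][1,4]benzodioxepine-3,7-dione
Product: 24 [(1R)-1-acetoxy-4-hydroxy-10-methoxy-5,8-dimethyl-3,7-dioxo-1H-isobenzofuro[4,5-b][1,4]benzodioxepin-11-yl]methyl acetate
Conditions: immobilised Burkholderia cepacia lipase, vinyl acetate (10 equiv), Et3N (0.1 equiv), THF, 35 °C
Reagents that add atoms: vinyl acetate, CC(=O)OC=C
Why: Lipase-mediated dynamic kinetic resolution of a cyclic acyl hemiacetal, as known for γ-hydroxybutenolides: amine-catalysed ring–chain tautomerism keeps the lactol enantiomers in equilibrium while the enzyme transfers acetyl to one of them, the (R) acetate being expected from the empirical secondary-alcohol rule (fused aryl carbon large, lactone oxygen medium). The primary alcohol is acetylated as well; the hydrogen-bonded phenol is not a lipase substrate.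

Step 17
Reactants: 24 [(1R)-1-acetoxy-4-hydroxy-10-methoxy-5,8-dimethyl-3,7-dioxo-1H-isobenzofuro[4,5-b][1,4]benzodioxepin-11-yl]methyl acetate
Product: 25 (1R)-1,4-dihydroxy-11-(hydroxymethyl)-10-methoxy-5,8-dimethyl-1H-isobenzofuro[4,5-b][1,4]benzodioxepine-3,7-dione
Conditions: immobilised Burkholderia cepacia lipase, n-BuOH (10 equiv), MTBE/THF (4:1), 25 °C; filtration, evaporation below 25 °C
Reagents that add atoms: none
Why: Lipase-catalysed alcoholysis breaks only acyl–oxygen bonds, so the C–O bonds at the lactol carbon are untouched and the configuration is retained; the anomeric acetate is an activated ester and goes first, the primary acetate follows. A neutral medium and cold isolation limit ring–chain equilibration of the product.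

## Compound list

1 | 2,2,6-trimethyl-4H-1,3-dioxin-4-one | CC1=CC(=O)OC(C)(C)O1 | starting material
2 | lithium dienolate of 1 (lithium 2,2-dimethyl-6-methylidene-6H-1,3-dioxin-4-olate) | C=C1C=C(O[Li])OC(C)(C)O1 | intermediate (not isolated)
3 | 2,2-dimethyl-6-(2-oxopropyl)-4H-1,3-dioxin-4-one | CC(=O)CC1=CC(=O)OC(C)(C)O1 | intermediate
4 | dilithium dianion of 3 (bis-enolate) | C=C(O[Li])C=C1C=C(O[Li])OC(C)(C)O1 | intermediate (not isolated)
5 | 6-(2,4-dioxopentyl)-2,2-dimethyl-4H-1,3-dioxin-4-one | CC(=O)CC(=O)CC1=CC(=O)OC(C)(C)O1 | intermediate
6 | methyl 3,5-dihydroxy-4-methylbenzoate | COC(=O)c1cc(O)c(C)c(O)c1 | starting material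
7 | methyl 3,5-bis(benzyloxy)-4-methylbenzoate | COC(=O)c1cc(OCc2ccccc2)c(C)c(OCc2ccccc2)c1 | intermediate
8 | [3,5-bis(benzyloxy)-4-methylphenyl]methanol | OCc1cc(OCc2ccccc2)c(C)c(OCc2ccccc2)c1 | intermediate
9 | [3,5-bis(benzyloxy)-2-bromo-4-methylphenyl]methanol | OCc1cc(OCc2ccccc2)c(C)c(OCc2ccccc2)c1Br | intermediate
10 | 3,5-bis(benzyloxy)-2-bromo-4-methylbenzaldehyde | O=Cc1cc(OCc2ccccc2)c(C)c(OCc2ccccc2)c1Br | intermediate
11 | 3,5-bis(benzyloxy)-2-bromo-4-methylbenzaldehyde dimethyl acetal | COC(OC)c1cc(OCc2ccccc2)c(C)c(OCc2ccccc2)c1Br | intermediate
12 | [2,4-bis(benzyloxy)-6-(dimethoxymethyl)-3-methylphenyl]lithium | COC(OC)c1cc(OCc2ccccc2)c(C)c(OCc2ccccc2)c1[Li] | intermediate (not isolated)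
13 | tert-butyl 2,4-bis(benzyloxy)-6-(dimethoxymethyl)-3-methylbenzoate | COC(OC)c1cc(OCc2ccccc2)c(C)c(OCc2ccccc2)c1C(=O)OC(C)(C)C | intermediate
14 | tert-butyl 6-(dimethoxymethyl)-2,4-dihydroxy-3-methylbenzoate | COC(OC)c1cc(O)c(C)c(O)c1C(=O)OC(C)(C)C | intermediate
15 | 3,5,7-trioxooct-1-en-1-one (acylketene) | CC(=O)CC(=O)CC(=O)C=C=O | intermediate (not isolated)
16 | tert-butyl 6-(dimethoxymethyl)-2-hydroxy-3-methyl-4-[(3,5,7-trioxooctanoyl)oxy]benzoate | CC(=O)CC(=O)CC(=O)CC(=O)Oc1cc(C(OC)OC)c(C(=O)OC(C)(C)C)c(O)c1C | intermediate (not isolated)
17 | tert-butyl 4-[(2,4-dihydroxy-6-methylbenzoyl)oxy]-6-(dimethoxymethyl)-2-hydroxy-3-methylbenzoate | Cc1cc(O)cc(O)c1C(=O)Oc1cc(C(OC)OC)c(C(=O)OC(C)(C)C)c(O)c1C | intermediate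
18 | tert-butyl 6-(dimethoxymethyl)-2-hydroxy-4-[(2-hydroxy-4-methoxy-6-methylbenzoyl)oxy]-3-methylbenzoate | COc1cc(C)c(C(=O)Oc2cc(C(OC)OC)c(C(=O)OC(C)(C)C)c(O)c2C)c(O)c1 | intermediate
19 | cyclic phenylboronate of 20 (2-phenyl-4H-1,3,2-benzodioxaborin bridging the C5 oxygen and the C6 CH2O) | COc1cc(C)c(C(=O)Oc2cc(C(OC)OC)c(C(=O)OC(C)(C)C)c(O)c2C)c2OB(c3ccccc3)OCc12 | intermediate (not isolated)
20 | tert-butyl 6-(dimethoxymethyl)-2-hydroxy-4-{[2-hydroxy-3-(hydroxymethyl)-4-methoxy-6-methylbenzoyl]oxy}-3-methylbenzoate | COc1cc(C)c(C(=O)Oc2cc(C(OC)OC)c(C(=O)OC(C)(C)C)c(O)c2C)c(O)c1CO | intermediate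
21 | tert-butyl 4-{[3-({[tert-butyl(dimethyl)silyl]oxy}methyl)-2-hydroxy-4-methoxy-6-methylbenzoyl]oxy}-6-(dimethoxymethyl)-2-hydroxy-3-methylbenzoate | COc1cc(C)c(C(=O)Oc2cc(C(OC)OC)c(C(=O)OC(C)(C)C)c(O)c2C)c(O)c1CO[Si](C)(C)C(C)(C)C | intermediate
22 | tert-butyl 4-({[tert-butyl(dimethyl)silyl]oxy}methyl)-6-(dimethoxymethyl)-8-hydroxy-3-methoxy-1,9-dimethyl-11-oxo-11H-dibenzo[b,e][1,4]dioxepine-7-carboxylate | COc1cc(C)c2c(c1CO[Si](C)(C)C(C)(C)C)Oc1c(c(C)c(O)c(C(=O)OC(C)(C)C)c1C(OC)OC)OC2=O | intermediate
23 | racemic 1,4-dihydroxy-11-(hydroxymethyl)-10-methoxy-5,8-dimethyl-1H-isobenzofuro[4,5-b][1,4]benzodioxepine-3,7-dione | COc1cc(C)c2c(c1CO)Oc1c(c(C)c(O)c3c1C(O)OC3=O)OC2=O | intermediate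
24 | [(1R)-1-acetoxy-4-hydroxy-10-methoxy-5,8-dimethyl-3,7-dioxo-1H-isobenzofuro[4,5-b][1,4]benzodioxepin-11-yl]methyl acetate | COc1cc(C)c2c(c1COC(C)=O)Oc1c(c(C)c(O)c3c1[C@H](OC(C)=O)OC3=O)OC2=O | intermediate
25 | (1R)-1,4-dihydroxy-11-(hydroxymethyl)-10-methoxy-5,8-dimethyl-1H-isobenzofuro[4,5-b][1,4]benzodioxepine-3,7-dione | COc1cc(C)c2c(c1CO)Oc1c(c(C)c(O)c3c1[C@H](O)OC3=O)OC2=O | target

## Step count and least certain steps

Total: 17 steps. Longest linear sequence: 15 steps (6 to 25 through steps 3 to 17); steps 1 and 2 form the short branch to 5.

**Step 10 (key step).** The most likely failure is loss of ring B from 16 before the aldol occurs. The aryl ester is a good leaving group, so Claisen-type attack of the chain C6 carbon, or lactonisation of the C5 enol oxygen, on the ester carbonyl would expel 14; over-acylation at the C4' hydroxyl is a lesser risk. The fallback reverses the order of events, aromatising first and acylating second. It sets out from 5: Et3N in CH2Cl2 without heating closes the dioxinone α-carbon onto the terminal ketone and gives 7-hydroxy-2,2,5-trimethyl-4H-1,3-benzodioxin-4-one F1. Irradiation of F1 at 300 nm with 14 in CH2Cl2 releases acetone and an ortho-quinone ketene, which the C2' hydroxyl captures. The fallback comes back at 17. No open-chain triketo ester is involved, so the Claisen and lactonisation paths do not exist.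

**Step 14.** The oxidation may be unselective: intermolecular coupling through the open C2 position of ring A, oxidation at the C3' methyl, or no reaction because both phenols are electron-poor. The fallback replaces oxidation by a halogen-based ether closure. It sets out from 14: NBS in MeCN at 0 °C brominates the only open ring carbon to give tert-butyl 5-bromo-6-(dimethoxymethyl)-2,4-dihydroxy-3-methylbenzoate F2. F2 is carried through the operations of steps 10 to 13: ketene capture and aromatisation give bromo depside F3, methylation gives F4, hydroxymethylation gives F5 and silylation gives F6. F6 is closed by intramolecular Ullmann etherification (CuI, N,N-dimethylglycine, Cs2CO3, dioxane, 90 °C), which comes back at 22.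

**Step 12.** The dimethyl acetal may ionise under hot carboxylic acid and boronic acid (acetal exchange with formaldehyde, or premature collapse onto the tert-butyl ester), or C–C bond formation may be slow on the hydrogen-bonded phenol. The fallback uses base instead of acid and goes through the aldehyde. It sets out from 18: MgCl2, Et3N and (CH2O)n in MeCN at reflux (magnesium phenoxide-directed ortho-formylation) give the C6 aldehyde, tert-butyl 6-(dimethoxymethyl)-4-[(3-formyl-2-hydroxy-4-methoxy-6-methylbenzoyl)oxy]-2-hydroxy-3-methylbenzoate F7. NaBH4 in THF/MeOH at −20 °C reduces F7 and comes back at 20.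

**Step 16.** The enzyme may accept the crowded lactol too slowly, since the lactol hydroxyl lies next to the diaryl ether and the C6 side chain, or it may acylate the other enantiomer. The fallback changes from an enzyme to a small-molecule acyl-transfer catalyst. It sets out from 23: acetic anhydride, iPr2NEt and a chiral isothiourea catalyst (benzotetramisole, used as the enantiomer that delivers the (R) acetate) in CHCl3 at 0 °C, an acylative dynamic kinetic resolution of a lactol. It comes back at 24 and makes no new compound (F0).

**Step 17.** Configuration may erode at the lactol carbon, because slow enzymatic cleavage of the hindered primary acetate leaves free lactol in solution with an alcohol for a long time. The fallback arranges that the last step removes only the activated anomeric acetate. It sets out from 20: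
- TBDPSCl and imidazole give the tert-butyldiphenylsilyl ether F8.
- The MnO2 closure of step 14 gives depsidone F9.
- The aqueous acid of step 15, which this silyl ether should survive, gives racemic lactol F10.
- The lipase acetylation of step 16 gives (R) acetate F11.
- HF·pyridine in THF/pyridine at 0 °C frees the primary alcohol to give (R) acetate alcohol F12.
- The lipase alcoholysis of step 17 then comes back at 25.

## Further compounds

F1 | step 10 | 7-hydroxy-2,2,5-trimethyl-4H-1,3-benzodioxin-4-one | Cc1cc(O)cc2OC(C)(C)OC(=O)c12
F2 | step 14 | tert-butyl 5-bromo-6-(dimethoxymethyl)-2,4-dihydroxy-3-methylbenzoate | COC(OC)c1c(Br)c(O)c(C)c(O)c1C(=O)OC(C)(C)C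
F3 | step 14 | tert-butyl 5-bromo-4-[(2,4-dihydroxy-6-methylbenzoyl)oxy]-6-(dimethoxymethyl)-2-hydroxy-3-methylbenzoate | Cc1cc(O)cc(O)c1C(=O)Oc1c(Br)c(C(OC)OC)c(C(=O)OC(C)(C)C)c(O)c1C
F4 | step 14 | tert-butyl 5-bromo-6-(dimethoxymethyl)-2-hydroxy-4-[(2-hydroxy-4-methoxy-6-methylbenzoyl)oxy]-3-methylbenzoate | COc1cc(C)c(C(=O)Oc2c(Br)c(C(OC)OC)c(C(=O)OC(C)(C)C)c(O)c2C)c(O)c1
F5 | step 14 | tert-butyl 5-bromo-6-(dimethoxymethyl)-2-hydroxy-4-{[2-hydroxy-3-(hydroxymethyl)-4-methoxy-6-methylbenzoyl]oxy}-3-methylbenzoate | COc1cc(C)c(C(=O)Oc2c(Br)c(C(OC)OC)c(C(=O)OC(C)(C)C)c(O)c2C)c(O)c1CO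
F6 | step 14 | tert-butyl 5-bromo-4-{[3-({[tert-butyl(dimethyl)silyl]oxy}methyl)-2-hydroxy-4-methoxy-6-methylbenzoyl]oxy}-6-(dimethoxymethyl)-2-hydroxy-3-methylbenzoate | COc1cc(C)c(C(=O)Oc2c(Br)c(C(OC)OC)c(C(=O)OC(C)(C)C)c(O)c2C)c(O)c1CO[Si](C)(C)C(C)(C)C
F7 | step 12 | tert-butyl 6-(dimethoxymethyl)-4-[(3-formyl-2-hydroxy-4-methoxy-6-methylbenzoyl)oxy]-2-hydroxy-3-methylbenzoate | COc1cc(C)c(C(=O)Oc2cc(C(OC)OC)c(C(=O)OC(C)(C)C)c(O)c2C)c(O)c1C=O
F0 | step 16 | none | none
F8 | step 17 | tert-butyl 4-{[3-({[tert-butyl(diphenyl)silyl]oxy}methyl)-2-hydroxy-4-methoxy-6-methylbenzoyl]oxy}-6-(dimethoxymethyl)-2-hydroxy-3-methylbenzoate | COc1cc(C)c(C(=O)Oc2cc(C(OC)OC)c(C(=O)OC(C)(C)C)c(O)c2C)c(O)c1CO[Si](c3ccccc3)(c4ccccc4)C(C)(C)C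
F9 | step 17 | tert-butyl 4-({[tert-butyl(diphenyl)silyl]oxy}methyl)-6-(dimethoxymethyl)-8-hydroxy-3-methoxy-1,9-dimethyl-11-oxo-11H-dibenzo[b,e][1,4]dioxepine-7-carboxylate | COc1cc(C)c2c(c1CO[Si](c5ccccc5)(c6ccccc6)C(C)(C)C)Oc1c(c(C)c(O)c(C(=O)OC(C)(C)C)c1C(OC)OC)OC2=O
F10 | step 17 | racemic 11-({[tert-butyl(diphenyl)silyl]oxy}methyl)-1,4-dihydroxy-10-methoxy-5,8-dimethyl-1H-isobenzofuro[4,5-b][1,4]benzodioxepine-3,7-dione | COc1cc(C)c2c(c1CO[Si](c5ccccc5)(c6ccccc6)C(C)(C)C)Oc1c(c(C)c(O)c3c1C(O)OC3=O)OC2=O
F11 | step 17 | (1R)-11-({[tert-butyl(diphenyl)silyl]oxy}methyl)-4-hydroxy-10-methoxy-5,8-dimethyl-3,7-dioxo-1H-isobenzofuro[4,5-b][1,4]benzodioxepin-1-yl acetate | COc1cc(C)c2c(c1CO[Si](c5ccccc5)(c6ccccc6)C(C)(C)C)Oc1c(c(C)c(O)c3c1[C@H](OC(C)=O)OC3=O)OC2=O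
F12 | step 17 | (1R)-4-hydroxy-11-(hydroxymethyl)-10-methoxy-5,8-dimethyl-3,7-dioxo-1H-isobenzofuro[4,5-b][1,4]benzodioxepin-1-yl acetate | COc1cc(C)c2c(c1CO)Oc1c(c(C)c(O)c3c1[C@H](OC(C)=O)OC3=O)OC2=O
A1 | alternative 1 | acetal-bridged depsidone (racemic at the acetal carbon) | COc1cc(C)c2c3c1COC1OC(=O)c4c(OCOC)c(C)c(OC2=O)c(O3)c41
A2 | alternative 1 | ring A silyl triflate tethered as a mixed acetal to the ring B lactone carrying a C1',C2' cyclic carbonate (racemic) | COc1cc(C)c([Si](C)(C)C)c(OS(=O)(=O)C(F)(F)F)c1COC1OC(=O)c2c(OCOC)c(C)c3OC(=O)Oc3c12
A3 | alternative 2 | depsidone-fused isocoumarin | COc1cc(C)c2c(c1COC(C)=O)Oc1c(c(C)c(O)c3c1C=COC3=O)OC2=O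
A4 | alternative 2 | vinylene carbonate | O=C1OC=CO1
A5 | alternative 2 | depsidone C5' carboxylic acid with C6'–H | COc1cc(C)c2c(c1COC(C)=O)Oc1c(c(C)c(O)c(C(=O)O)c1)OC2=O
A6 | alternative 3 | protected depsidone with methoxymethyl ether at C4' | COc1cc(C)c2c(c1CO[Si](C)(C)C(C)(C)C)Oc1c(c(C)c(OCOC)c(C(=O)OC(C)(C)C)c1C(OC)OC)OC2=O
A7 | alternative 3 | phenyl but-2-ynoate | CC#CC(=O)Oc1ccccc1
A8 | alternative 3 | ring B 2-alkylidene-1,3-benzodioxole diene (dienyl ketene acetal) | C=C(OC)C(CO[Si](C)(C)C(C)(C)C)=C1Oc2c(O1)c(C)c(OCOC)c(C(=O)OC(C)(C)C)c2C(OC)OC
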